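**Retrosynthetic overview**
- The strategy rests on ring A: the hydroxyl carbon C1 and the aryloxy carbon C2 are neighbours, followed by bromine on C3, C4 and C5 and hydrogen on C6. Ring A is therefore 3,4,5-tribromophenol with one extra ortho oxygen, and the C1–O/C2–O pair corresponds to the C=O and C=N2 carbons of an ortho-quinone diazide.
- Key disconnection: the bond between the ether oxygen and C2 of ring A. Ring B arrives as 2,4-dibromophenol (the O–H donor) and ring A as the quinoid carbene precursor, so the hindered ether and the free C1 hydroxyl should appear together without protecting groups.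
- The diazide goes back through the ortho-aminophenol and ortho-nitrophenol to mirror-symmetric 3,4,5-tribromophenol, which comes from 1,2,3-tribromobenzene by C–H borylation at C5 and oxidation.
- No ring is formed: both benzene rings are bought, ring A is functionalised first with oxygen, then with nitrogen on the adjacent carbon, and the two rings are joined in the last step. The target has no stereocentre or stereogenic axis.

Key step: step 6

**Route**

Step 1
Reactants: 1 1,2,3-tribromobenzene
Product: 2 2-(3,4,5-tribromophenyl)-4,4,5,5-tetramethyl-1,3,2-dioxaborolane
Conditions: B2pin2 (1.0 equiv), [Ir(OMe)(cod)]2 (1.5 mol%), 4,4'-di-tert-butyl-2,2'-bipyridine (3 mol%), THF, 60 °C, N2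
Reagents that add atoms: bis(pinacolato)diboron, CC1(C)OB(OC1(C)C)B1OC(C)(C)C(C)(C)O1
Why: Iridium-catalysed aromatic C–H borylation is governed by sterics, and C5 is the only C–H of 1 with no ortho bromine, so a single boronate should form while the C–Br bonds are left alone.

Step 2
Reactants: 2 2-(3,4,5-tribromophenyl)-4,4,5,5-tetramethyl-1,3,2-dioxaborolane
Product: 3 3,4,5-tribromophenol
Conditions: Oxone (2KHSO5·KHSO4·K2SO4, 1.1 equiv KHSO5), acetone/H2O, rt; aq NaHSO3 quench
Reagents that add atoms: potassium peroxymonosulfate (KHSO5, active part of Oxone), [K+].[O-]S(=O)(=O)OO
Why: Oxidation of the aryl boronate by peroxide addition to boron, 1,2-aryl shift from boron to oxygen and hydrolysis of the borate ester should give the phenol with the oxygen exactly where boron sat.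

Step 3
Reactants: 3 3,4,5-tribromophenol
Product: 4 3,4,5-tribromo-2-nitrophenol
Conditions: HNO3 (65%, 1.05 equiv), AcOH/CH2Cl2, 0 to 10 °C
Reagents that add atoms: nitric acid, O[N+](=O)[O-]
Why: Electrophilic aromatic nitration directed by the hydroxyl group can only go ortho because the para carbon carries bromine, the two ortho sites are equivalent by symmetry, and the first nitro group (hydrogen-bonded to the OH) deactivates the ring against a second one under these mild, stoichiometric conditions.

Step 4
Reactants: 4 3,4,5-tribromo-2-nitrophenol
Product: 5 2-amino-3,4,5-tribromophenol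
Conditions: SnCl2·2H2O (5 equiv), conc. HCl, EtOH, 60 °C, N2; then aq NaHCO3 to pH 7, EtOAc
Reagents that add atoms: none
Why: Dissolving-metal-salt reduction of a nitroarene with SnCl2 proceeds by electron and proton transfer and, with no hydrogenolysis catalyst present, should leave all three aryl bromides in place.

Step 5
Reactants: 5 2-amino-3,4,5-tribromophenol
Product: 7 3,4,5-tribromo-6-diazocyclohexa-2,4-dien-1-one, via diazonium chloride 6 (not isolated)
Conditions: NaNO2 (1.1 equiv), aq HCl/AcOH, 0–5 °C; then NaHCO3 to pH 6–7, extraction into CH2Cl2, dark, below 20 °C, solution not taken to dryness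
Reagents that add atoms: sodium nitrite (NaNO2), [Na+].[O-]N=O
Why: Diazotisation of an ortho-aminophenol gives an ortho-hydroxy diazonium ion whose phenol is acidic enough to be deprotonated by bicarbonate, which should deliver the neutral diazo oxide (ortho-quinone diazide), a class that is known to be isolable when the ring is polyhalogenated.

Step 6
Reactants: 7 3,4,5-tribromo-6-diazocyclohexa-2,4-dien-1-one; 8 2,4-dibromophenol
Product: 10 3,4,5-tribromo-2-(2,4-dibromophenoxy)phenol, via oxonium ylide 9 (not isolated)
Conditions: Rh2(OAc)4 (2 mol%), 8 (4 equiv), 4 Å MS, ClCH2CH2Cl, 40–60 °C, dark, Ar, 7 added by syringe pump over several hours; excess 8 recovered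
Reagents that add atoms: none
Why: Proposed new method: dirhodium tetraacetate should expel dinitrogen from 7 to give an electrophilic quinoid rhodium carbenoid at C2 of ring A, the phenolic oxygen of 8 should add to this carbon to give oxonium ylide 9, and a proton shift to the former carbonyl oxygen should rearomatise ring A to the 2-aryloxyphenol 10. The closest known reaction types are the dirhodium-catalysed O–H insertion of diazonaphthoquinones into alcohols, which gives ortho-alkoxy naphthols, and the O–H insertion of rhodium or copper carbenoids from diazocarbonyl compounds into phenols; new here is the pairing of a monocyclic tribrominated benzoquinone diazide with a weakly nucleophilic bromophenol. No ring is closed and no stereocentre is created. The position of the ether is dictated by where the diazo group sits, so the step needs only chemoselectivity for O–H insertion over Wolff ring contraction, azo coupling and C–H arylation at C6 of 8. This should be secured by metal catalysis in the dark under dry, neutral conditions, by a low standing concentration of 7, and by a large excess of the deactivated, para-blocked phenol; the three bromines raise the electrophilicity of the carbenoid and the gain in aromaticity drives the proton transfer. The bromine on C3, which would shut down displacement chemistry at the doubly flanked C2, should matter little because the oxygen bonds to a trigonal carbenoid carbon and displaces no leaving group.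

**Compound list**
1 | 1,2,3-tribromobenzene | Brc1cccc(Br)c1Br | starting material
2 | 2-(3,4,5-tribromophenyl)-4,4,5,5-tetramethyl-1,3,2-dioxaborolane | CC1(C)OB(c2cc(Br)c(Br)c(Br)c2)OC1(C)C | intermediate
3 | 3,4,5-tribromophenol | Oc1cc(Br)c(Br)c(Br)c1 | intermediate
4 | 3,4,5-tribromo-2-nitrophenol | Oc1cc(Br)c(Br)c(Br)c1[N+](=O)[O-] | intermediate
5 | 2-amino-3,4,5-tribromophenol | Nc1c(O)cc(Br)c(Br)c1Br | intermediate
6 | 2,3,4-tribromo-6-hydroxybenzenediazonium chloride (diazonium chloride) | Oc1cc(Br)c(Br)c(Br)c1[N+]#N.[Cl-] | intermediate
7 | 3,4,5-tribromo-6-diazocyclohexa-2,4-dien-1-one (ortho-quinone diazide of ring A) | O=C1C=C(Br)C(Br)=C(Br)C1=[N+]=[N-] | intermediate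
8 | 2,4-dibromophenol | Oc1ccc(Br)cc1Br | starting material
9 | oxonium ylide, 3,4,5-tribromo-2-[(2,4-dibromophenyl)oxonio]phenolate | [O-]c1cc(Br)c(Br)c(Br)c1[OH+]c1ccc(Br)cc1Br | intermediate
10 | 3,4,5-tribromo-2-(2,4-dibromophenoxy)phenol | Oc1cc(Br)c(Br)c(Br)c1Oc1ccc(Br)cc1Br | target

**Step count**
Total steps: 6. Longest linear sequence: 6 steps (1 to 10; 8 is bought and enters in the last step).

**Steps most likely to fail**

Step 6 (proposed new method). The carbenoid may not be intercepted by the phenol oxygen: dinitrogen loss may be followed by Wolff ring contraction to a cyclopentadienyl ketene, the diazo oxide may act as a diazonium electrophile and azo-couple at C6 of the phenol, the carbenoid may dimerise or insert into a C–H bond, or traces of water may be inserted instead. The fallback reverses the roles of the rings and uses known chemistry: ring A becomes the oxygen nucleophile and ring B a diaryliodonium electrophile, the established way to hindered polybrominated diaryl ethers. It sets out from nitrophenol 4. O-methylation (MeI, K2CO3, DMF) should give 1,2,3-tribromo-5-methoxy-4-nitrobenzene F1, and reduction with SnCl2·2H2O and HCl in EtOH should give 2,3,4-tribromo-6-methoxyaniline F2. Diazotisation (NaNO2, H2SO4/AcOH, 0 °C) should give 2,3,4-tribromo-6-methoxybenzenediazonium hydrogen sulfate F3, which on copper-mediated hydroxy-dediazoniation (Cu2O, Cu(NO3)2, water, room temperature) should give 2,3,4-tribromo-6-methoxyphenol F4. Its sodium salt would be O-arylated with bis(2,4-dibromophenyl)iodonium chloride F5 (prepared from 1,3-dibromobenzene and iodyl sulfate in H2SO4, then chloride exchange) in aqueous NaOH/dioxane at reflux to give 1,2,3-tribromo-4-(2,4-dibromophenoxy)-5-methoxybenzene F6. Cleavage of the methyl ether with BBr3 in CH2Cl2 (−78 °C to room temperature) brings the fallback back to the route at target 10.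

Step 3. Nitration may go astray by ipso attack at the para carbon C4 with loss of bromine, by a second nitration at the other ortho site, or by oxidation of the phenol to quinoid material. The fallback brings in the nitrogen by azo coupling in place of nitration. It sets out from phenol 3, whose phenoxide (aq NaOH/pyridine, 0 °C) would be coupled at the free ortho carbon with 4-nitrobenzenediazonium tetrafluoroborate to give 3,4,5-tribromo-2-[(E)-(4-nitrophenyl)diazenyl]phenol F7. Reductive cleavage of the azo bond with Na2S2O4 in aqueous EtOH at 70 °C should then give the aminophenol directly, so the fallback bypasses 4 and comes back to the route at 5.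

Step 5. The weakly basic, poorly soluble amine may diazotise incompletely and couple with its own diazonium ion, and the neutral diazo oxide may lose dinitrogen through light or warmth during neutralisation and extraction. The fallback carries the carbene precursor as a storable salt and never isolates the diazo oxide. It sets out from 5, which with tert-butyl nitrite and BF3·OEt2 in THF at −15 °C, followed by precipitation with Et2O, should give 2,3,4-tribromo-6-hydroxybenzenediazonium tetrafluoroborate F8. Stirring this salt with solid NaHCO3 in cold CH2Cl2 in the dark, followed by filtration, should release a solution of 7, at which point the fallback rejoins the route; the solution is fed straight into step 6.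

**Further compounds**
F1 | step 6 | 1,2,3-tribromo-5-methoxy-4-nitrobenzene | COc1cc(Br)c(Br)c(Br)c1[N+](=O)[O-]
F2 | step 6 | 2,3,4-tribromo-6-methoxyaniline | COc1cc(Br)c(Br)c(Br)c1N
F3 | step 6 | 2,3,4-tribromo-6-methoxybenzenediazonium hydrogen sulfate | COc1cc(Br)c(Br)c(Br)c1[N+]#N.OS(=O)(=O)[O-]
F4 | step 6 | 2,3,4-tribromo-6-methoxyphenol | COc1cc(Br)c(Br)c(Br)c1O
F5 | step 6 | bis(2,4-dibromophenyl)iodonium chloride | Brc1ccc([I+]c2ccc(Br)cc2Br)c(Br)c1.[Cl-]
F6 | step 6 | 1,2,3-tribromo-4-(2,4-dibromophenoxy)-5-methoxybenzene | COc1cc(Br)c(Br)c(Br)c1Oc1ccc(Br)cc1Br
F7 | step 3 | 3,4,5-tribromo-2-[(E)-(4-nitrophenyl)diazenyl]phenol | Oc1cc(Br)c(Br)c(Br)c1/N=N/c1ccc(cc1)[N+](=O)[O-]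
F8 | step 5 | 2,3,4-tribromo-6-hydroxybenzenediazonium tetrafluoroborate | Oc1cc(Br)c(Br)c(Br)c1[N+]#N.F[B-](F)(F)F
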